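## Analysis of the target

Compound 18 is a dearomatised, twice C-alkylated acylphloroglucinol in which a six-membered carbocycle shares one bond with a 2,3-dihydrofuran. The atoms are labelled here as follows: C1 carries the (R)-2-methylbutanoyl group, C2 is the enol-ether carbon, C3 the quaternary carbon with the prenyl group, C4 and C6 are ketones and C5 is the gem-dimethyl carbon; the five-membered ring is completed by O7 (on C2), C8 and the methylene C9 (on C3), and C8 carries the tertiary carbinol carbon C10 with its methyl and 4-methylpent-3-enyl groups. There are four stereocentres, C3 (S), C8 (R), C10 (S) and the (R) carbon of the acyl chain: C8 and C10 are neighbours, C3 and C8 stand in a 1,3-relationship across the dihydrofuran with the prenyl group cis to the C10 substituent, and the acyl stereocentre is too remote to influence the others. The sensitive groups are two trisubstituted alkenes (which rule out late oxidation of the side arm), a tertiary alcohol four carbons from an alkene (cycloetherification or elimination in strong acid), the C4 ketone held between two quaternary carbons (retro-Claisen cleavage by nucleophilic base), the enol ether of a β-tricarbonyl system and the enolisable α-carbon of the acyl group. The difficulty is C3: it is quaternary, lies between two carbonyl carbons, and must be set relative to C8 although no stereocentre is attached to it. The strategy rests on the arm C9–C8–C10, which has the pattern of a 1,2,3-triol whose primary carbon C9 is bonded to C3 in place of oxygen and whose secondary oxygen has become the enol-ether oxygen O7 on C2. The arm can therefore be delivered as one chiral two-point reagent, the carbon end of which bonds to C3 and the oxygen end of which condenses with C2.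

## Retrosynthetic reasoning

The first bond cut is C2–O7. In 18 this is the enol-ether bond of a vinylogous ester, which forms under acid without touching a stereocentre. Cutting it, with the C10 oxygen carried as its silyl ether (17), opens the dihydrofuran to the monocyclic hydroxy triketone 16. A fused bicycle with ring-related stereocentres thereby becomes a flat carbocycle with a side arm. In the forward direction the C8 hydroxyl of 16 has to choose C2 over C4 and has to win against the C10 oxygen. The first is secured because only the hemiketal at C2 can lose the elements of water (towards C1); the second by keeping the C10 oxygen silylated until the ring is closed.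

The C8 hydroxyl of 16 is traced back to the sulfate monoester 15. This costs nothing, because 15 is what a 1,2-cyclic sulfate leaves behind when its primary carbon is attacked. It also has a use: while base is present the C8 oxygen is an unreactive sulfate anion and cannot add to the C4 ketone.

The second skeletal bond cut is C3–C9, which divides 15 into trione 7 and cyclic sulfate 14. C3 is the only carbon–carbon junction between a carbocycle that is easy to make without stereochemistry and an arm that holds both oxygenated stereocentres. A cut at C8–C9 or C8–C10 would instead demand a stereoselective carbonyl addition next to the crowded quaternary carbon. The fragments are of similar size, and C8 and C10 arrive finished. The forward reaction has to alkylate the dianion of 7 on carbon, at C3 and not at C1 or oxygen, at the primary carbon of 14, and from the enolate face that puts the prenyl group cis to the arm. That last point has no handle in the substrate and is left to a chiral ammonium counter-ion, with separation of the C3 epimers behind it. Making C3 before the dihydrofuran exists is deliberate: a prenyl group introduced last onto the closed ring would enter anti to the C8 substituent and end up trans to it, the opposite of what 18 needs.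

Cyclic sulfate 14 is cut at its two S–O bonds to diol 13, and the silyl ether of 13 is taken back to triol 10. The tertiary hydroxyl is told apart from the other two by transient silylation of the primary and secondary positions (11, 12) within one operation. Triol 10 is cut at C1–O and C2–O to the 2,3-epoxy alcohol 9. Base-mediated hydrolysis inverts C2 and retains C3, so the (2S,3S) epoxide maps onto (8R,10S) of 18. Epoxide 9 comes from geraniol 8 by asymmetric epoxidation of the allylic alkene, the only point at which absolute configuration enters the arm, and one that leaves the distal alkene alone.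

Trione 7 is cut at the two C5–methyl bonds to the prenylated acylphloroglucinol 6, at the ring–prenyl bond to 4 and prenyl bromide 5, and at the ring–acyl bond to phloroglucinol 2 and acid 1 (through its chloride 3). Aromatic substitution places all carbon substituents on a symmetrical ring and the acyl stereocentre is bought. Dearomatisation by double methylation is left to the end of this arm so that the earlier intermediates are stable phenols.

## Alternatives that were turned down

Alternative 1: The carbocycle is disconnected at C1–C2 and C3–C4 and built onto a preformed chiral dihydrofuran.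
- **Forward key step:** the 2-stannyl dihydrofuran A1 is coupled with the 4-chlorocyclobutenone A2 under Pd(PPh3)4 (zerovalent palladium) to form C1–C2. The adduct opens on warming to a dienylketene, and 6π-electrocyclisation forms C3–C4 to give cyclohexadienone A3.
- **For:** each event has close precedent and there is no carbon-versus-oxygen alkylation question. C3 is made inside a ring that already carries C8, so the ketene carbon should bond anti to the C8 side chain and leave the prenyl group cis, as in 18. On control of C3 this route is stronger than the chosen one.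
- **Against:** A3 is far from 18. C5 has one methyl, C6 is an isopropyl enol ether and C1 has no acyl group, so enol-ether hydrolysis, C5 methylation, C-acylation at C1 with an epimerisable acyl donor and desilylation must follow. A1 is an acid-labile, tetrasubstituted stannyl enol ether that itself needs several steps.
- **Comparison:** the step count would be roughly double. The chosen strategy gives up substrate control at C3 but brings in the acyl group in its first step and ends at 18 with no steps after the key step.

Alternative 2: The carbocycle is disconnected at C1–C2 by an intramolecular Claisen (Dieckmann-type) condensation of lactone A4, which already carries the whole acyl chain.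
- **Forward key step:** the C1 enolate of the side-chain β-diketone attacks the lactone carbonyl C2. The carbocycle closes, the lactone opens to the C8 alkoxide, and acid returns that oxygen to C2 to give A5, which is the same compound as intermediate 17 of the chosen route.
- **For:** A5 is one deprotection from 18. C3 would be set earlier, by acylating an α-prenyl lactone enolate anti to the C8 substituent, so it is again substrate-controlled and stronger on that point.
- **Against:** A4 contains a non-enolisable diketone (C4, C5, C6) that is prone to retro-Claisen cleavage under the very base the closure needs. Forming C3–C4 requires C-acylation of a hindered lactone enolate by a hindered acyl donor, where O-acylation competes. The lactone carbonyl attacked in the key step is neopentyl.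
- **Comparison:** both routes pass through the same last intermediate, but this one reaches it by a long and fragile linear sequence. The chosen route reaches it convergently from two robust fragments.

Alternative 3: The carbocycle is disconnected at C1–C6 and C3–C4 in a (3+3) sense.
- **Forward key step:** the cyclic enol ether A6 is acylated at C3 and, after the double bond has moved to the exocyclic position, at C1 by the diacid chloride A7 (Effenberger-type cyclisation), giving the bicyclic vinylogous ester A8.
- **For:** the carbocycle with its gem-dimethyl carbon is made in one step, and C3 is again formed on a ring that already bears C8, so anti attack should give the right relative configuration.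
- **Against:** double C-acylations of this kind are characteristically inefficient, with O-acylation leading to pyranones. Hydrogen chloride is released next to an enol ether, a tertiary silyl ether and two trisubstituted alkenes. A8 lacks the acyl group, and C1 is then a vinylic CH of a vinylogous ester, so acylation needs halogenation and metalation beside a cleavage-prone diketone.
- **Comparison:** it is shorter to the core than alternative 1, but the key step is expected to be low-yielding and the route ends short of 18. The chosen strategy trades substrate control at C3 for a complete carbon skeleton before the key step.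

Key step: step 8

Assumption: commercial (R)-2-methylbutanoic acid is taken to be of sufficient enantiomeric purity, and 9 is used at the enantiomeric purity the catalytic epoxidation delivers, since minor stereoisomers are removed as diastereomers after step 8.

## Route

Step 1
Reactants: 1 (R)-2-methylbutanoic acid; 2 phloroglucinol (benzene-1,3,5-triol)
Product: 4 (2R)-2-methyl-1-(2,4,6-trihydroxyphenyl)butan-1-one, via (R)-2-methylbutanoyl chloride 3 (not isolated)
Conditions: (COCl)2, DMF (cat.), CH2Cl2, 0 °C → rt; then 2, AlCl3 (3.5 equiv), PhNO2/CH2Cl2, 0 °C → rt; aq HCl work-up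
Reagents that add atoms: none
Why: Friedel–Crafts C-acylation of a very electron-rich, symmetrical arene gives a single regioisomer, and the acylated ring is deactivated towards a second acylation. The stereocentre is not involved in the bond formation; low temperature and short exposure to the Lewis acid are meant to limit enolisation.

Step 2
Reactants: 4 (2R)-2-methyl-1-(2,4,6-trihydroxyphenyl)butan-1-one; 5 prenyl bromide (1-bromo-3-methylbut-2-ene)
Product: 6 (2R)-2-methyl-1-[2,4,6-trihydroxy-3-(3-methylbut-2-en-1-yl)phenyl]butan-1-one
Conditions: 5 (0.95 equiv), 10% aq KOH, 0 °C; then aq HCl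
Reagents that add atoms: none
Why: C-alkylation of a phloroglucinol phenoxide by an allylic bromide; aqueous base favours carbon over oxygen, and the two free ring positions are equivalent. A slight deficit of bromide holds back the bis-prenyl product, which is removed by chromatography.

Step 3
Reactants: 6 (2R)-2-methyl-1-[2,4,6-trihydroxy-3-(3-methylbut-2-en-1-yl)phenyl]butan-1-one
Product: 7 3,5-dihydroxy-4,4-dimethyl-2-[(2R)-2-methylbutanoyl]-6-(3-methylbut-2-en-1-yl)cyclohexa-2,5-dien-1-one (dienol form of the 2-acyl-4,4-dimethyl-6-prenylcyclohexane-1,3,5-trione)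
Conditions: NaOMe (3.5 equiv), MeI (2.3 equiv), MeOH, 0 °C → rt; then aq HCl
Reagents that add atoms: iodomethane, CI
Why: Dearomatising double C-methylation of the acylphloroglucinol polyanion in methanol, where hydrogen bonding to oxygen favours carbon alkylation; the unsubstituted ring carbon is the least hindered site and takes both methyl groups. The acyl α-hydrogen is protected from exchange because the tricarbonyl system is already an anion.

Step 4
Reactants: 8 geraniol
Product: 9 [(2S,3S)-3-methyl-3-(4-methylpent-3-en-1-yl)oxiran-2-yl]methanol ((2S,3S)-2,3-epoxygeraniol)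
Conditions: Ti(OiPr)4 (5 mol %), L-(+)-diethyl tartrate (7.5 mol %), t-BuOOH, 4 Å MS, CH2Cl2, −20 °C
Reagents that add atoms: tert-butyl hydroperoxide, CC(C)(C)OO
Why: Sharpless asymmetric epoxidation: the titanium tartrate catalyst binds the allylic hydroxyl, so only the 2,3-alkene is oxidised and the distal trisubstituted alkene is left. With the L-(+)-tartrate, oxygen is delivered to the face that gives the (2S,3S) epoxide, which fixes the future C8 (after inversion) and C10.

Step 5
Reactants: 9 [(2S,3S)-3-methyl-3-(4-methylpent-3-en-1-yl)oxiran-2-yl]methanol
Product: 10 (2R,3S)-3,7-dimethyloct-6-ene-1,2,3-triol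
Conditions: 0.5 M aq NaOH, t-BuOH, 75 °C
Reagents that add atoms: water, O
Why: Payne rearrangement to the terminal epoxy alcohol (inversion at C2, C3 untouched) followed by hydroxide opening at the primary carbon. Direct base opening at C2 leads to the same triol; only attack at the tertiary C3, which is not expected in base, would erode the enantiomeric purity.

Step 6
Reactants: 10 (2R,3S)-3,7-dimethyloct-6-ene-1,2,3-triol
Product: 13 (2R,3S)-3,7-dimethyl-3-[(triethylsilyl)oxy]oct-6-ene-1,2-diol, via bis(trimethylsilyl) ether 11 (not isolated), via mixed tris-silyl ether 12 (not isolated)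
Conditions: Me3SiCl (2.1 equiv), Et3N, CH2Cl2, −78 → −20 °C; then 2,6-lutidine, Et3SiOTf (1.3 equiv), −78 → 0 °C; aqueous work-up; then PPTS (cat.), MeOH, 0 °C
Reagents that add atoms: triethylsilyl trifluoromethanesulfonate, CC[Si](CC)(CC)OS(=O)(=O)C(F)(F)F
Why: Transient silyl protection: the chlorosilane silylates the primary and secondary hydroxyls far faster than the tertiary one, the silyl triflate then caps the tertiary hydroxyl, and trimethylsilyl ethers are methanolysed much faster than a tertiary triethylsilyl ether. Acidic rather than basic cleavage is used so that the triethylsilyl group does not migrate to the neighbouring secondary oxygen.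

Step 7
Reactants: 13 (2R,3S)-3,7-dimethyl-3-[(triethylsilyl)oxy]oct-6-ene-1,2-diol
Product: 14 (4R)-4-[(2S)-6-methyl-2-[(triethylsilyl)oxy]hept-5-en-2-yl]-1,3,2-dioxathiolane 2,2-dioxide
Conditions: SO2Cl2 (1.1 equiv), Et3N (3 equiv), CH2Cl2, −78 → −20 °C
Reagents that add atoms: sulfuryl chloride, O=S(=O)(Cl)Cl
Why: Direct cyclic sulfation of a 1,2-diol: the primary hydroxyl forms a chlorosulfate that is captured by the neighbouring secondary hydroxyl in a five-membered closure, with no change at a stereocentre. No oxidant is used, so the trisubstituted alkene, which would not survive the usual RuCl3/NaIO4 oxidation of a cyclic sulfite, is untouched; low temperature and excess amine suppress chlorination.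

Step 8
Reactants: 7 3,5-dihydroxy-4,4-dimethyl-2-[(2R)-2-methylbutanoyl]-6-(3-methylbut-2-en-1-yl)cyclohexa-2,5-dien-1-one; 14 (4R)-4-[(2S)-6-methyl-2-[(triethylsilyl)oxy]hept-5-en-2-yl]-1,3,2-dioxathiolane 2,2-dioxide
Product: 18 (2R,3aS)-2-[(2S)-2-hydroxy-6-methylhept-5-en-2-yl]-5,5-dimethyl-7-[(2R)-2-methylbutanoyl]-3a-(3-methylbut-2-en-1-yl)-3,3a-dihydro-1-benzofuran-4,6(2H,5H)-dione, via sulfate monoester 15 (not isolated), via hydroxy triketone 16 (not isolated), via silyl ether 17 (not isolated)
Conditions: 7, CsOH·H2O (2.05 equiv), 4 Å MS, toluene/CH2Cl2, 0 °C; N-(9-anthracenylmethyl)-O-allylcinchoninium or -cinchonidinium bromide (10 mol %, the pseudoenantiomer chosen for the required face at C3), 14, −40 → 0 °C; solvent exchange, then H2SO4 (1.1 equiv), H2O (3 equiv), THF, rt; then 1 M aq HCl, rt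
Reagents that add atoms: none
Why: Proposed new method: the dianion of 7 carries its second, more basic charge in the C2–C3–C4 diketonate, so C3 is the most nucleophilic carbon (C1 is a tricarbonyl-stabilised, fully substituted centre) and should open 14 by SN2 at the unhindered CH2 rather than at C8, which is flanked by the fully substituted C10; the closest known reactions are the opening of 1,2-cyclic sulfates at their primary carbon by malonate and β-keto ester anions and the phase-transfer alkylative dearomatisation of acylphloroglucinols. The result is sulfate monoester 15, in which the C8 oxygen stays masked as a non-nucleophilic anion, so that it cannot add to the non-enolisable C4 ketone and start a retro-Claisen cleavage while base is present. Acid then cleaves 15 at the S–O bond (no bond to C8 is broken, hence retention) to give 16, whose C8 hydroxyl adds to the C2 carbonyl in a 5-exo-trig closure; loss of water towards C1 gives the dihydrofuran enol ether 17, and aqueous HCl removes the tertiary triethylsilyl group. Only C2 can dehydrate, because the hemiketal at C4 has no α-hydrogen on either side and simply reverts, and the silyl ether keeps the C10 oxygen from competing for C2 in a six-membered closure during this stage. Carbon alkylation is needed over oxygen alkylation: a soft caesium/ammonium ion pair in a solvent of low polarity is chosen for this, and any enol ether formed on oxygen is hydrolysed in the acid stage back to 7, which can be recovered. C3 is the only new stereocentre; the enolate is planar and the nearest stereocentre of 14 is two atoms from the reacting carbon, so no useful substrate control is expected and the facial bias has to come from the chiral ammonium counter-ion. Because 14 is a single enantiomer the two C3 outcomes are diastereomers (prenyl cis or trans to the C8 side chain on the new ring) and are separable by chromatography after ring closure, and the pseudoenantiomer of the ammonium salt that leads to the cis diastereomer is assigned by a test reaction. C8 and C10 are carried over unchanged from 14.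

## Compound list

1 | (R)-2-methylbutanoic acid | CC[C@@H](C)C(O)=O | starting material
2 | phloroglucinol (benzene-1,3,5-triol) | Oc1cc(O)cc(O)c1 | starting material
3 | (R)-2-methylbutanoyl chloride | CC[C@@H](C)C(Cl)=O | intermediate (not isolated)
4 | (2R)-2-methyl-1-(2,4,6-trihydroxyphenyl)butan-1-one | CC[C@@H](C)C(=O)c1c(O)cc(O)cc1O | intermediate
5 | prenyl bromide (1-bromo-3-methylbut-2-ene) | CC(C)=CCBr | starting material
6 | (2R)-2-methyl-1-[2,4,6-trihydroxy-3-(3-methylbut-2-en-1-yl)phenyl]butan-1-one | CC[C@@H](C)C(=O)c1c(O)cc(O)c(CC=C(C)C)c1O | intermediate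
7 | 3,5-dihydroxy-4,4-dimethyl-2-[(2R)-2-methylbutanoyl]-6-(3-methylbut-2-en-1-yl)cyclohexa-2,5-dien-1-one | CC[C@@H](C)C(=O)C1=C(O)C(C)(C)C(O)=C(CC=C(C)C)C1=O | intermediate
8 | geraniol | CC(C)=CCC/C(C)=C/CO | starting material
9 | [(2S,3S)-3-methyl-3-(4-methylpent-3-en-1-yl)oxiran-2-yl]methanol | OC[C@@H]1O[C@@]1(C)CCC=C(C)C | intermediate
10 | (2R,3S)-3,7-dimethyloct-6-ene-1,2,3-triol | OC[C@H]([C@@](C)(O)CCC=C(C)C)O | intermediate
11 | (2R,3S)-3,7-dimethyl-1,2-bis[(trimethylsilyl)oxy]oct-6-en-3-ol | C[Si](C)(C)OC[C@H]([C@@](C)(O)CCC=C(C)C)O[Si](C)(C)C | intermediate (not isolated)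
12 | triethyl{[(2R,3S)-3,7-dimethyl-1,2-bis[(trimethylsilyl)oxy]oct-6-en-3-yl]oxy}silane | C[Si](C)(C)OC[C@H]([C@@](C)(O[Si](CC)(CC)CC)CCC=C(C)C)O[Si](C)(C)C | intermediate (not isolated)
13 | (2R,3S)-3,7-dimethyl-3-[(triethylsilyl)oxy]oct-6-ene-1,2-diol | OC[C@H]([C@@](C)(O[Si](CC)(CC)CC)CCC=C(C)C)O | intermediate
14 | (4R)-4-[(2S)-6-methyl-2-[(triethylsilyl)oxy]hept-5-en-2-yl]-1,3,2-dioxathiolane 2,2-dioxide | O=S1(=O)OC[C@H]([C@@](C)(O[Si](CC)(CC)CC)CCC=C(C)C)O1 | intermediate
15 | (2R,3S)-1-[(1S)-2-hydroxy-5,5-dimethyl-3-[(2R)-2-methylbutanoyl]-1-(3-methylbut-2-en-1-yl)-4,6-dioxocyclohex-2-en-1-yl]-3,7-dimethyl-3-[(triethylsilyl)oxy]oct-6-en-2-yl hydrogen sulfate (drawn as the free acid; present in the flask as its dicaesium salt) | CC[C@@H](C)C(=O)C1=C(O)[C@](CC=C(C)C)(C[C@@H](OS(O)(=O)=O)[C@@](C)(O[Si](CC)(CC)CC)CCC=C(C)C)C(=O)C(C)(C)C1=O | intermediate (not isolated)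
16 | (6S)-5-hydroxy-6-[(2R,3S)-2-hydroxy-3,7-dimethyl-3-[(triethylsilyl)oxy]oct-6-en-1-yl]-2,2-dimethyl-4-[(2R)-2-methylbutanoyl]-6-(3-methylbut-2-en-1-yl)cyclohex-4-ene-1,3-dione | CC[C@@H](C)C(=O)C1=C(O)[C@](CC=C(C)C)(C[C@@H](O)[C@@](C)(O[Si](CC)(CC)CC)CCC=C(C)C)C(=O)C(C)(C)C1=O | intermediate (not isolated)
17 | (2R,3aS)-5,5-dimethyl-7-[(2R)-2-methylbutanoyl]-2-[(2S)-6-methyl-2-[(triethylsilyl)oxy]hept-5-en-2-yl]-3a-(3-methylbut-2-en-1-yl)-3,3a-dihydro-1-benzofuran-4,6(2H,5H)-dione | CC[C@@H](C)C(=O)C1=C2O[C@@H]([C@@](C)(O[Si](CC)(CC)CC)CCC=C(C)C)C[C@]2(CC=C(C)C)C(=O)C(C)(C)C1=O | intermediate (not isolated)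
18 | (2R,3aS)-2-[(2S)-2-hydroxy-6-methylhept-5-en-2-yl]-5,5-dimethyl-7-[(2R)-2-methylbutanoyl]-3a-(3-methylbut-2-en-1-yl)-3,3a-dihydro-1-benzofuran-4,6(2H,5H)-dione | CC[C@@H](C)C(=O)C1=C2O[C@@H]([C@@](C)(O)CCC=C(C)C)C[C@]2(CC=C(C)C)C(=O)C(C)(C)C1=O | target

## Step count and least certain steps

Total step count: 8. Longest linear sequence: 5 steps (steps 4, 5, 6, 7 and 8, from geraniol 8); the trione arm is 3 steps (1, 2, 3) before step 8.

**Step 8 (key step, Proposed new method).**
- **What may go wrong:** alkylation on oxygen, or none at all, because C3 of the dianion is a fully substituted, weakly nucleophilic carbon and the sulfate is a hard sp3 electrophile. Next is poor facial selection at C3, since nothing in the substrate biases the enolate faces. In the acid stage, early loss of the silyl group could be followed by six-membered closure through the C10 oxygen.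
- **Fallback (known reaction types):** it sets out from 13. Selective sulfonylation of the primary hydroxyl (TsCl, pyridine, 0 °C) gives (2R,3S)-2-hydroxy-3,7-dimethyl-3-[(triethylsilyl)oxy]oct-6-en-1-yl 4-methylbenzenesulfonate F1, and Dess–Martin oxidation gives the α-tosyloxy ketone (3S)-3,7-dimethyl-2-oxo-3-[(triethylsilyl)oxy]oct-6-en-1-yl 4-methylbenzenesulfonate F2. α-Sulfonyloxy and α-halo ketones are soft electrophiles that alkylate 2-substituted cyclic 1,3-dicarbonyl anions on carbon (the first stage of a Feist–Benary synthesis). The dianion of 7 (K2CO3, NaI for an in-situ Finkelstein exchange, acetone) should therefore give the C3-alkylated ketone (6S)-6-[(3S)-3,7-dimethyl-2-oxo-3-[(triethylsilyl)oxy]oct-6-en-1-yl]-5-hydroxy-2,2-dimethyl-4-[(2R)-2-methylbutanoyl]-6-(3-methylbut-2-en-1-yl)cyclohex-4-ene-1,3-dione F3, together with its C3 epimer. Corey–Bakshi–Shibata reduction of the side-chain ketone ((S)-2-methyl-CBS-oxazaborolidine, catecholborane, −78 °C, chosen on the large/small model to give the 8R carbinol) comes back to the route at 16, which is taken through the acid stage of step 8. The ring carbonyls are either tied up in the enolised tricarbonyl system or flanked by two quaternary carbons. The C3 epimers are separated at the stage of 18.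

**Step 7.**
- **What may go wrong:** chlorination of the trisubstituted alkene by the sulfuryl reagent, or chloride opening of the sulfate as it forms.
- **Fallback:** from 13, Mitsunobu cyclodehydration (PPh3, DIAD) activates the primary hydroxyl and closes the terminal epoxide triethyl({(2S)-6-methyl-2-[(2R)-oxiran-2-yl]hept-5-en-2-yl}oxy)silane F4 with retention at C8. The dianion of 7 opens F4 at its CH2 (LiClO4, THF, warming), and protonation comes back to the route at 16. The epoxide is the weaker electrophile and frees the C8 alkoxide under basic conditions, which is why it is the reserve and not the first choice.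

**Step 6.**
- **What may go wrong:** incomplete discrimination between the hydroxyls, silyl exchange between the trimethylsilyl ethers and the silyl triflate, or silyl migration from the tertiary to the secondary oxygen.
- **Fallback:** from 10, acetylation of the primary and secondary hydroxyls (Ac2O, pyridine, 0 °C) gives (2R,3S)-3-hydroxy-3,7-dimethyloct-6-ene-1,2-diyl diacetate F5. Silylation (Et3SiOTf, 2,6-lutidine) gives (2R,3S)-3,7-dimethyl-3-[(triethylsilyl)oxy]oct-6-ene-1,2-diyl diacetate F6. Reductive removal of both acetates with i-Bu2AlH at −78 °C, where no alkoxide is held at a temperature that allows migration, comes back to the route at 13.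

**Step 1.**
- **What may go wrong:** partial racemisation of the acyl α-carbon by enolisation of the Lewis-acid-bound acid chloride or ketone.
- **Fallback:** from 2 and 1. Phloroglucinol is converted into 1,3,5-tris(methoxymethoxy)benzene F7 (NaH, MOMCl, DMF) and the acid into the Weinreb amide (2R)-N-methoxy-N,2-dimethylbutanamide F8 (MeNHOMe·HCl, carbodiimide coupling). Ring lithiation of F7 (n-BuLi, THF, 0 °C) and addition to F8 give (2R)-2-methyl-1-[2,4,6-tris(methoxymethoxy)phenyl]butan-1-one F9. Mild acetal cleavage (HCl, MeOH, rt) comes back to the route at 4 without a Lewis acid.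

**Step 3 (with step 2).**
- **What may go wrong:** methylation at the prenyl-bearing ring carbon or on oxygen, giving constitutional isomers of 7 that are hard to separate.
- **Fallback:** from 4, the order of the alkylations is reversed. Double methylation first (NaOMe, MeI, MeOH) gives 3,5-dihydroxy-4,4-dimethyl-2-[(2R)-2-methylbutanoyl]cyclohexa-2,5-dien-1-one F10, which has only one ring carbon left for alkylation. C-prenylation with 5 (aq KOH, 0 °C) comes back to the route at 7.

## Further compounds

F1 | step 8 | (2R,3S)-2-hydroxy-3,7-dimethyl-3-[(triethylsilyl)oxy]oct-6-en-1-yl 4-methylbenzenesulfonate | Cc1ccc(cc1)S(=O)(=O)OC[C@H]([C@@](C)(O[Si](CC)(CC)CC)CCC=C(C)C)O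
F2 | step 8 | (3S)-3,7-dimethyl-2-oxo-3-[(triethylsilyl)oxy]oct-6-en-1-yl 4-methylbenzenesulfonate | Cc1ccc(cc1)S(=O)(=O)OCC(=O)[C@@](C)(O[Si](CC)(CC)CC)CCC=C(C)C
F3 | step 8 | (6S)-6-[(3S)-3,7-dimethyl-2-oxo-3-[(triethylsilyl)oxy]oct-6-en-1-yl]-5-hydroxy-2,2-dimethyl-4-[(2R)-2-methylbutanoyl]-6-(3-methylbut-2-en-1-yl)cyclohex-4-ene-1,3-dione | CC[C@@H](C)C(=O)C1=C(O)[C@](CC=C(C)C)(CC(=O)[C@@](C)(O[Si](CC)(CC)CC)CCC=C(C)C)C(=O)C(C)(C)C1=O
F4 | step 7 | triethyl({(2S)-6-methyl-2-[(2R)-oxiran-2-yl]hept-5-en-2-yl}oxy)silane | C1O[C@H]1[C@@](C)(O[Si](CC)(CC)CC)CCC=C(C)C
F5 | step 6 | (2R,3S)-3-hydroxy-3,7-dimethyloct-6-ene-1,2-diyl diacetate | CC(=O)OC[C@H]([C@@](C)(O)CCC=C(C)C)OC(C)=O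
F6 | step 6 | (2R,3S)-3,7-dimethyl-3-[(triethylsilyl)oxy]oct-6-ene-1,2-diyl diacetate | CC(=O)OC[C@H]([C@@](C)(O[Si](CC)(CC)CC)CCC=C(C)C)OC(C)=O
F7 | step 1 | 1,3,5-tris(methoxymethoxy)benzene | COCOc1cc(OCOC)cc(OCOC)c1
F8 | step 1 | (2R)-N-methoxy-N,2-dimethylbutanamide | CC[C@@H](C)C(=O)N(C)OC
F9 | step 1 | (2R)-2-methyl-1-[2,4,6-tris(methoxymethoxy)phenyl]butan-1-one | CC[C@@H](C)C(=O)c1c(OCOC)cc(OCOC)cc1OCOC
F10 | step 3 | 3,5-dihydroxy-4,4-dimethyl-2-[(2R)-2-methylbutanoyl]cyclohexa-2,5-dien-1-one | CC[C@@H](C)C(=O)C1=C(O)C(C)(C)C(O)=CC1=O
A1 | alternative 1 | tributyl[(5R)-5-[(2S)-6-methyl-2-[(triethylsilyl)oxy]hept-5-en-2-yl]-3-(3-methylbut-2-en-1-yl)-4,5-dihydrofuran-2-yl]stannane | CCCC[Sn](CCCC)(CCCC)C1=C(CC=C(C)C)C[C@@H](O1)[C@@](C)(O[Si](CC)(CC)CC)CCC=C(C)C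
A2 | alternative 1 | 4-chloro-2-methyl-3-(propan-2-yloxy)cyclobut-2-en-1-one (racemic) | CC1=C(OC(C)C)C(Cl)C1=O
A3 | alternative 1 | (2R,3aS)-5-methyl-2-[(2S)-6-methyl-2-[(triethylsilyl)oxy]hept-5-en-2-yl]-3a-(3-methylbut-2-en-1-yl)-6-(propan-2-yloxy)-3,3a-dihydro-1-benzofuran-4(2H)-one | C1=C2O[C@@H]([C@@](C)(O[Si](CC)(CC)CC)CCC=C(C)C)C[C@]2(CC=C(C)C)C(=O)C(C)=C1OC(C)C
A4 | alternative 2 | (3R,5R)-5-[(2S)-6-methyl-2-[(triethylsilyl)oxy]hept-5-en-2-yl]-3-(3-methylbut-2-en-1-yl)-3-[(6R)-2,2,6-trimethyl-3,5-dioxooctanoyl]oxolan-2-one | CC[C@@H](C)C(=O)CC(=O)C(C)(C)C(=O)[C@@]1(CC=C(C)C)C[C@H]([C@@](C)(O[Si](CC)(CC)CC)CCC=C(C)C)OC1=O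
A5 | alternative 2 | (2R,3aS)-5,5-dimethyl-7-[(2R)-2-methylbutanoyl]-2-[(2S)-6-methyl-2-[(triethylsilyl)oxy]hept-5-en-2-yl]-3a-(3-methylbut-2-en-1-yl)-3,3a-dihydro-1-benzofuran-4,6(2H,5H)-dione | CC[C@@H](C)C(=O)C1=C2O[C@@H]([C@@](C)(O[Si](CC)(CC)CC)CCC=C(C)C)C[C@]2(CC=C(C)C)C(=O)C(C)(C)C1=O
A6 | alternative 3 | triethyl({(2S)-6-methyl-2-[(2R)-5-methyl-4-(3-methylbut-2-en-1-yl)-2,3-dihydrofuran-2-yl]hept-5-en-2-yl}oxy)silane | CC1=C(CC=C(C)C)C[C@@H](O1)[C@@](C)(O[Si](CC)(CC)CC)CCC=C(C)C
A7 | alternative 3 | 2,2-dimethylpropanedioyl dichloride | CC(C)(C(Cl)=O)C(Cl)=O
A8 | alternative 3 | (2R,3aS)-5,5-dimethyl-2-[(2S)-6-methyl-2-[(triethylsilyl)oxy]hept-5-en-2-yl]-3a-(3-methylbut-2-en-1-yl)-3,3a-dihydro-1-benzofuran-4,6(2H,5H)-dione | O=C1C=C2O[C@@H]([C@@](C)(O[Si](CC)(CC)CC)CCC=C(C)C)C[C@]2(CC=C(C)C)C(=O)C1(C)C
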